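## Structural features

The target is a germacranolide: a ten-membered carbocycle (C1–C10) with two ring double bonds that are both cis within the ring. C4=C5 is Z and carries the C15 methyl; C1=C10 is E by the CIP rules only because C10 carries the C14 methyl ester. Between the two olefins lies a cis-2,3-epoxide that is allylic on both sides. An α-methylene-γ-butyrolactone (O6–C12(=O)–C11(=C13)–C7) is trans-fused across C6–C7. The ring stereocentres are C2, C3 and the contiguous run C6–C7–C8–C9 (2R,3S,6R,7S,8S,9S): O6 and O9 lie on one side of the ring, C11 and O8 on the other, and the epoxide oxygen is on the side of O6 and O9. The vicinal oxygens O8 and O9 carry different esters with their own stereocentres: (2S,3S)-2,3-epoxy-2-methylbutanoate on O8 and (R)-2-methylbutanoate on O9. Fragile groups are the doubly allylic epoxide (acid, soft nucleophiles, zerovalent palladium), the methylene lactone and the enoate (alkoxides), and the O8/O9 esters (acyl shift). The real difficulty is the medium ring with two defined olefin geometries, the trans relation of O8 and O9, their differentiation, and a late order of events that spares epoxide and lactone. The key step exploits two features: C14, C10, C1, C2, C3, C4 and C5 form a seven-carbon unit that becomes a 3-methyltropone ring once C14 is bonded to C5, and C6–C9 is a four-carbon unit with cis oxygens at both ends.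

## Logic of the disconnections

32 ⇒ 26 + 30. The O8–acyl bond is cut first because the epoxy ester is the most sensitive appendage. This removes two stereocentres and one epoxide. The forward step must acylate a hindered hydroxyl without acyl shift from O9 and without touching either oxirane. 30 is traced through 29 and 28 to 27 by removing the oxirane oxygen; the forward epoxidation must be reagent-controlled.

26 ⇒ 23 + 24 (through 25). The O9–acyl bond is cut and O8 becomes a benzyl-type ether. The two oxygens are then told apart by synthesis rather than by selective acylation of a diol. The forward acylation must not epimerise 24.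

23 ⇒ 22. The O6–C12 and C11–C12 bonds are cut, which removes carbon monoxide and leaves a C7 ethynyl group and a free O6 hydroxyl. The methylene lactone is a Michael acceptor and is therefore made after every alkoxide step; the alkyne is inert to the oxidants used earlier. The forward step must carbonylate at O6 only and tolerate the vinyl epoxide.

22 ⇒ 19. One C–O bond of the 2,3-epoxide is opened to a cis-2,3-diol, so both oxygens can be set earlier on a rigid framework. The forward step must turn a cis-diol into a cis-epoxide with net retention at both carbons.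

19 ⇒ 17 (through 18). The C14–C5 bond is re-formed and C1=C10 is converted back to a 1,2-epoxide. The flexible ring becomes a rigid bicyclo[4.4.1]undecanone in which faces are defined and both olefin geometries are stored. The forward fragmentation needs the C4–O bond anti-periplanar to C5–C14, and C10 must not carry a better β-leaving group than the 1,2-epoxide; O9 is therefore a free hydroxyl and O8 an ether at that stage.

17 ⇒ 16 ⇒ 14 ⇒ 13. The oxygens at C1/C2, C3/C4 and C8/C9 are removed in turn. All come from olefin faces that the bicycle distinguishes. The exception is the C4 oxygen, which must sit on the hindered face and can only be delivered from O6 through a carbonate. The forward order must keep O6 acylated while a 3,4-epoxide exists, because a free O6 alkoxide could fragment C5–C6.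

13 ⇒ 12 ⇒ 11 ⇒ 9 + 10. The C7–C11 bond is cut with allylic transposition, which returns the 2-ene-1,4-diol pattern. The carbon must enter anti to the C9 oxygen so that it ends up trans to O6; a suprafacial sigmatropic shift from O9 would give the wrong face. The forward step must be γ-selective and anti.

9 ⇒ 8 ⇒ 7. The two acetates are made equal again and the racemate is accepted. The forward step must choose one enantiomer and one of its two acetates.

7 ⇒ 5 + 6. C5–C6 and C9–C10 are cut. Two rings and four stereocentres fall away and two flat, achiral components remain. The forward step must be periselective and exo-selective.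

5 ⇒ 3 ⇒ 2 ⇒ 1. The seven-membered ring is contracted by removing the carbene carbon, and the diene is re-aromatised. The forward steps must add the carbene to the enol-ether double bond only.

## Other disconnections considered

Alternative 1: The cut is C1–C2. In the forward direction the open-chain E β-iodoenoate aldehyde A2 is treated with CrCl2 and catalytic NiCl2; the vinylchromium species adds to the C2 aldehyde and closes the ten-membered ring as the C2 carbinol A1.
- In favour: every stereocentre of A2 can be set in an open chain under reagent control, so no resolution is needed. On material throughput this is better than the chosen plan, which can use at most half of 7.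
- In favour: the C1=C10 geometry is fixed in A2 before ring closure, which is better than relying on the elimination in step 13.
- Equal: O8 and O9 arrive differentiated in A1, as in 22.
- Against: a ten-membered ring with two cis olefins is closed by a carbonyl addition at high dilution, with little control over C2. A1 as drawn has O2 and O3 on the same side, so a single displacement would give the trans-epoxide; the same double-inversion manoeuvre as in step 14 would be needed.
- Against: a large excess of a divalent chromium salt is needed, and A2 itself would need a long linear sequence.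
- Comparison: structurally the alternative builds the ring last and the chosen plan builds it first and then edits it. Mechanistically it is a polar organometallic addition against a pericyclic reaction. In step economy the chosen plan gains ring, olefin geometry and four stereocentres in one step from two simple components, and pays with a resolution and a long oxidation sequence.

Alternative 2: The cut is C4=C5. A diisopropylsilylene bridge between O3 and O6 holds the C4 isopropenyl and C5 vinyl groups of diene A4 together, and second-generation Grubbs catalyst closes the seven-membered dioxasilepine A3.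
- Equal: the small ring enforces the Z geometry of the trisubstituted olefin, as reliably as the bicyclic fragmentation does here.
- Better: two enantiopure halves are joined convergently and no resolution is needed.
- Better: in A3 the C2 mesylate is trans to O3, so one displacement closes the cis-epoxide. This is a cleaner epoxide endgame than step 14.
- Against: the metathesis does not close the ten-membered ring. A separate C1–C10 ring closure is still required and must give the E enoate.
- Against: ring-closing metathesis between a 1,1-disubstituted and a hindered allylic olefin is slow, and the second 1,1-disubstituted olefin of A4 (the future C11=C13) can compete.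
- Against: the protecting-group load is high (three silyl ethers, a silylene, a benzyl ether and a mesylate).
- Comparison: structurally the medium ring is formed late; mechanistically olefin geometry is set by catalysis on a tether rather than by fragmentation of a bicycle; step economy is likely poorer after the key step.

Alternative 3: The cut is C2–C3 together with O–C3. The allylic diphenylsulfonium salt A6 is deprotonated; the ylide adds to the C2 aldehyde and the alkoxide displaces diphenyl sulfide, which closes the ring and the oxirane in one step to give A5.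
- Better: ring and the most fragile function appear together at a late stage, with no diol-to-epoxide sequence.
- In favour: no transition metal is needed.
- Against: semi-stabilised allylic ylides tend to give trans-epoxides or mixtures, and the two new stereocentres depend on substrate control in a ring-closing transition state. The chosen plan sets both carbons on a rigid bicycle.
- Against: the ylide can add in conjugate fashion to the enal or react through its γ-terminus.
- Against: A5 lacks C13, so a lactone enolate methylenation must follow in the presence of the vinyl epoxide. That is less safe than the neutral carbonylation of step 15.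
- Comparison: structurally convergent and late-closing; mechanistically ionic and stepwise; step economy is probably similar to alternative 1 and no better than the chosen plan once the synthesis of A6 is counted.

Key step: step 4

Remarks on the chemistry (assumptions):
- Germacrane locants are used for every intermediate (C14 = bridging carbonyl or ester carbon, C15 = methyl on C4, C11–C13 = lactone carbons).
- Cycloadduct 7 carries the C4 methyl group and is therefore chiral and racemic, not meso. Step 5 is planned as a regiodivergent resolution, so at most half of 7 is useful.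
- A suprafacial [3,3] shift from an O9 ester would place C11 cis to O6, whereas 32 needs trans. C11 is therefore introduced by anti-SN2' substitution.
- The oxygen on C4 can leave in the fragmentation only if it is anti to C5–C14, which is the face of the diene bridge away from C14. It is therefore delivered from O6.
- The SMILES of 5, 6 and 7 were checked against 32 and are consistent: 7 as drawn has the configuration of 32 at C6 and C9, the O9 acid is R, and the O8 acid is the cis (angelate-derived) 2S,3S epoxide.

## Route

Step 1
Reactants: 1 3-methylanisole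
Product: 2 1-methoxy-5-methylcyclohexa-1,4-diene
Conditions: Li, NH3(l), THF, t-BuOH, −78 → −33 °C
Reagents that add atoms: none
Why: Birch reduction; both donor substituents end on the remaining double bonds, giving the skipped diene with an enol-ether double bond ready for carbene addition.

Step 2
Reactants: 2 1-methoxy-5-methylcyclohexa-1,4-diene
Product: 3 (±)-7,7-dibromo-1-methoxy-3-methylbicyclo[4.1.0]hept-3-ene
Conditions: CHBr3, KOt-Bu, pentane, −20 → 0 °C
Reagents that add atoms: bromoform, BrC(Br)Br
Why: dihalocarbene cyclopropanation; the electrophilic carbene should add to the more electron-rich enol-ether double bond and leave the methyl-substituted olefin.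

Step 3
Reactants: 3 (±)-7,7-dibromo-1-methoxy-3-methylbicyclo[4.1.0]hept-3-ene
Product: 5 3-methyltropone, via 2-bromo-6-methylcyclohepta-2,5-dien-1-one 4 (not isolated)
Conditions: pyridine, H2O, 100 °C
Reagents that add atoms: water, O
Why: methoxy-assisted electrocyclic opening of the gem-dibromocyclopropane (cyclopropyl-to-allyl cation ring expansion), hydrolysis to the bromodienone and loss of HBr should give the tropone with the methyl group on C3.

Step 4
Reactants: 5 3-methyltropone; 6 (1E,3E)-buta-1,3-diene-1,4-diyl diacetate
Product: 7 (±)-(5R*,6S*,9R*,10S*)-6,9-diacetoxy-4-methylbicyclo[4.4.1]undeca-1,3,7-trien-14-one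
Conditions: toluene, BHT (cat.), 110 °C, sealed tube, 6 in excess
Reagents that add atoms: none
Why: Thermally allowed, concerted, suprafacial [6π+4π] cycloaddition between C2/C7 of the tropone and the termini of the s-cis diene; the closest known reaction type is the exo-selective [6+4] addition of tropone to 1-acyloxybuta-1,3-dienes. The new cyclohept-4-enone ring (C14, C5–C10) and with it the ten-membered carbocycle are both closed by the simultaneous intermolecular formation of C5–C6 and C9–C10, so no tethered chain has to be folded. C5 and C10 are set because both new bonds form on one face of the planar tropone, which makes H5 and H10 cis. C6 and C9 are set by the E,E geometry of the diene together with the exo transition state, in which C7 and C8 lie under the carbonyl and not under the triene; both acetoxy groups then end on the ring face that carries H5 and H10, the cis O6/O9 relation of 32. The step needs periselectivity over [4+2] modes and exo selectivity; the electron-rich diene paired with the electron-poor 6π partner and the repulsive secondary overlap of the endo arrangement should provide both. The diene is symmetrical, so no regiochemical question arises and the C4 methyl only slows bond formation at the neighbouring terminus. The adduct is racemic; the absolute configuration is selected in step 5.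

Step 5
Reactants: 7 (±)-6,9-diacetoxy-4-methylbicyclo[4.4.1]undeca-1,3,7-trien-14-one
Product: 8 (5R,6S,9R,10S)-6-acetoxy-9-hydroxy-4-methylbicyclo[4.4.1]undeca-1,3,7-trien-14-one
Conditions: Burkholderia cepacia lipase (immobilised), pH 7 phosphate buffer/MTBE, 30 °C, stopped after one acetate per molecule is cleaved
Reagents that add atoms: none
Why: lipase-catalysed enantio- and regioselective ester hydrolysis used as a regiodivergent resolution; by the empirical preference of lipases for the (R)-carbinol centre whose larger flank has CIP priority (here the bridgehead), the (5R,6S,9R,10S) enantiomer should lose its C9 acetate and the antipode its C6 acetate, so the two monoacetates are constitutional isomers and separable; no stereocentre is formed.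

Step 6
Reactants: 8 (5R,6S,9R,10S)-6-acetoxy-9-hydroxy-4-methylbicyclo[4.4.1]undeca-1,3,7-trien-14-one
Product: 9 (5R,6S,9R,10S)-6-acetoxy-9-(diethoxyphosphoryloxy)-4-methylbicyclo[4.4.1]undeca-1,3,7-trien-14-one
Conditions: ClP(O)(OEt)2, pyridine, DMAP (cat.), CH2Cl2, 0 °C
Reagents that add atoms: diethyl chlorophosphate, CCOP(Cl)(=O)OCC
Why: phosphorylation of the allylic alcohol supplies the leaving group for copper-mediated allylic substitution; the C6 acetate stays as protecting group.

Step 7
Reactants: 9 the C9 diethyl phosphate; 10 ethynyltrimethylsilane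
Product: 11 6-acetoxy-4-methyl-7-[(trimethylsilyl)ethynyl]bicyclo[4.4.1]undeca-1,3,8-trien-14-one (alkynyl group trans to O6)
Conditions: CuCl (10 mol%), 1,10-phenanthroline (12 mol%), LiOt-Bu, THF, 20 °C
Reagents that add atoms: none
Why: copper-catalysed γ-selective allyl–alkyne coupling (anti-SN2' substitution by a copper acetylide); the alkynyl group should enter at C7 on the face opposite to the departing C9 phosphate, which sets C7 trans to O6 and moves the olefin to C8=C9; copper-mediated SN2' substitutions of 2-ene-1,4-diol diesters are known to leave the second ester in place.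

Step 8
Reactants: 11 6-acetoxy-7-[(trimethylsilyl)ethynyl] trienone
Product: 12 7-ethynyl-6-hydroxy-4-methylbicyclo[4.4.1]undeca-1,3,8-trien-14-one (ethynyl trans to O6)
Conditions: K2CO3 (cat.), MeOH, 0 °C
Reagents that add atoms: none
Why: methanolysis of the acetate and protodesilylation of the alkynylsilane; the α-hydrogens of the ketone are at bridgeheads (Bredt's rule), so the β-oxygenated ketone cannot eliminate.

Step 9
Reactants: 12 7-ethynyl-6-hydroxy trienone
Product: 13 tert-butyl carbonate of 12 at O6
Conditions: Boc2O, DMAP (cat.), CH2Cl2, 20 °C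
Reagents that add atoms: di-tert-butyl dicarbonate, CC(C)(C)OC(=O)OC(=O)OC(C)(C)C
Why: carbonate formation; it removes the donor ability of O6, so C5–C6 cannot fragment once C4 is oxygenated, and it installs the internal nucleophile for C4.

Step 10
Reactants: 13 tert-butyl carbonate
Product: 14 3,4:8,9-bis-epoxide of 13 (3,4-oxirane oxygen syn to C14; 8,9-oxirane oxygen cis to O6 and trans to the ethynyl group)
Conditions: dimethyldioxirane (2.1 equiv), acetone/CH2Cl2, −40 → 0 °C
Reagents that add atoms: dimethyldioxirane, CC1(C)OO1
Why: electrophilic epoxidation under steric control; the trisubstituted C3=C4 bond should react first on the face syn to the one-carbon bridge (the other face is screened by C6 and C9), then C8=C9 on the face away from the C7 ethynyl group and from C1, while C1=C2 is deactivated by the adjacent oxirane and the alkyne is inert; this sets C3, C4, C8 and C9.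

Step 11
Reactants: 14 bis-epoxide
Product: 16 cyclic 4,6-carbonate with 3-hydroxy, 9-hydroxy and 8-(4-methoxybenzyloxy) groups, via epoxy cyclic carbonate 15 (not isolated)
Conditions: BF3·OEt2 (0.3 equiv), CH2Cl2, −78 °C; then 4-methoxybenzyl alcohol, −78 → −20 °C
Reagents that add atoms: (4-methoxyphenyl)methanol, COc1ccc(CO)cc1
Why: Lewis-acid-promoted epoxide opening by the neighbouring tert-butyl carbonate (6-exo attack of the carbonyl oxygen at tertiary C4 with inversion, loss of isobutene) should place the C4 oxygen anti to C5–C14 and free the C3 hydroxyl; the 8,9-epoxide is then opened by the alcohol at C8 with inversion, because backside attack at C9 would have to come from the concave side below the bridgehead, so O8 ends cis to the C7 substituent and trans to O9.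

Step 12
Reactants: 16 cyclic carbonate diol
Product: 17 1,2-epoxide of 16 (oxirane oxygen cis to the C3 hydroxyl, syn to C14)
Conditions: VO(acac)2 (5 mol%), t-BuOOH, CH2Cl2, 0 → 20 °C
Reagents that add atoms: tert-butyl hydroperoxide, CC(C)(C)OO
Why: hydroxyl-directed epoxidation of a cyclic allylic alcohol; the C3 hydroxyl should deliver oxygen to its own face of C1=C2, setting C1 and C2, and the allylic direction outruns the homoallylic one from O9.

Step 13
Reactants: 17 epoxy cyclic carbonate ketone
Product: 19 methyl (1(10)E,4Z)-7-ethynyl-2,3,6,9-tetrahydroxy-8-(4-methoxybenzyloxy)-4-methylcyclodeca-1(10),4-diene-10-carboxylate, via β,γ-epoxy ester 18 (not isolated)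
Conditions: NaOMe, MeOH, 0 → 20 °C; aq. NH4Cl
Reagents that add atoms: sodium methoxide, [Na+].[O-]C
Why: Grob fragmentation followed by E1cB epoxide opening; methoxide adds to the non-enolisable bridging ketone, and the hemiketal alkoxide should cleave C14–C5 anti-periplanar to the C4–O carbonate bond, so C4=C5 is Z by the bicyclic geometry, C14 becomes the methyl ester and O6 loses CO2. The ester enolate at C10 then opens the 1,2-epoxide to the C1=C10 enoate with C9 and C2 cis, leaving O2 and O3 on the same side.

Step 14
Reactants: 19 tetraol
Product: 22 methyl (1(10)E,4Z)-2,3-epoxy-7-ethynyl-6,9-dihydroxy-8-(4-methoxybenzyloxy)-4-methylcyclodeca-1(10),4-diene-10-carboxylate, via cyclic orthoacetate 20 (not isolated), via chloro acetate 21 (not isolated)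
Conditions: MeC(OMe)3, PPTS (cat.), CH2Cl2, 20 °C; evaporation; Me3SiCl, CH2Cl2, 0 °C; evaporation; K2CO3, MeOH, 0 °C
Reagents that add atoms: none
Why: diol-to-epoxide conversion through a cyclic orthoester, chloride opening of the acetoxonium ion and base-induced ring closure; two inversions at the same carbon should give the cis-epoxide with the original sense of both C–O bonds whichever carbon chloride attacks, and hydroxyls acetylated on the way are freed in the methanolysis.

Step 15
Reactants: 22 epoxy diol
Product: 23 methyl (1(10)E,4Z)-2,3-epoxy-9-hydroxy-8-(4-methoxybenzyloxy)-4-methyl-12-oxo-6,12-epoxycyclodeca... i.e. the trans-fused 6,12-olide with C11=C13 methylene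
Conditions: PdCl2 (5 mol%), thiourea (5 mol%), CO (1 atm), acetone, 50 °C
Reagents that add atoms: carbon monoxide, [C-]#[O+]
Why: palladium-catalysed cyclocarbonylation of a homopropargylic alcohol; the O6 alkoxycarbonyl–palladium species should add across the ethynyl group and protonolysis gives the trans-fused α-methylene-γ-lactone directly, while O9 cannot reach the alkyne through a fused ring.

Step 16
Reactants: 23 hydroxy lactone; 24 (R)-2-methylbutanoic acid
Product: 25 9-O-[(R)-2-methylbutanoyl] derivative of 23
Conditions: N,N'-diisopropylcarbodiimide, DMAP (cat.), CH2Cl2, 0 °C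
Reagents that add atoms: none
Why: Steglich esterification of the only free hydroxyl; the low temperature should limit epimerisation of the acid α-centre.

Step 17
Reactants: 25 O9 ester
Product: 26 8-hydroxy compound (O8 free, O9 ester)
Conditions: DDQ, CH2Cl2/pH 7 buffer, 0 °C
Reagents that add atoms: none
Why: oxidative cleavage of the 4-methoxybenzyl ether under neutral conditions, which should spare the vinyl epoxide, the enoate and the methylene lactone.

Step 18
Reactants: 27 angelic acid
Product: 28 (Z)-2-methylbut-2-en-1-ol
Conditions: LiAlH4, Et2O, 0 °C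
Reagents that add atoms: none
Why: hydride reduction of the carboxylic acid to the allylic alcohol with retention of the Z geometry.

Step 19
Reactants: 28 (Z)-2-methylbut-2-en-1-ol
Product: 29 ((2R,3S)-2,3-dimethyloxiran-2-yl)methanol
Conditions: Ti(OiPr)4 (cat.), D-(−)-diisopropyl tartrate, t-BuOOH, 4 Å molecular sieves, CH2Cl2, −20 °C
Reagents that add atoms: tert-butyl hydroperoxide, CC(C)(C)OO
Why: Sharpless asymmetric epoxidation; the D-tartrate complex should deliver oxygen to the face of the Z-allylic alcohol that gives the (2R,3S)-epoxy alcohol, with the cis geometry retained.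

Step 20
Reactants: 29 epoxy alcohol
Product: 30 (2S,3S)-2,3-dimethyloxirane-2-carboxylic acid
Conditions: TEMPO (cat.), PhI(OAc)2, MeCN/H2O, 20 °C
Reagents that add atoms: water, O
Why: nitroxyl-catalysed oxidation of the primary alcohol through the aldehyde hydrate to the acid; the stereocentres are untouched and the C2 descriptor changes only through the priority change.

Step 21
Reactants: 26 8-hydroxy compound; 30 (2S,3S)-2,3-dimethyloxirane-2-carboxylic acid
Product: 32 CNP0485260.1, via mixed anhydride 31 (not isolated)
Conditions: 2,4,6-trichlorobenzoyl chloride, Et3N, THF, 0 °C; then 26, DMAP, toluene, 20 °C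
Reagents that add atoms: none
Why: Yamaguchi esterification; the pre-formed mixed anhydride should acylate the hindered C8 hydroxyl under mild conditions that leave both oxiranes and the lactone intact and give little time for O9-to-O8 acyl shift.

## Compound list

1 | 3-methylanisole | COc1cccc(C)c1 | starting material
2 | 1-methoxy-5-methylcyclohexa-1,4-diene | COC1=CCC=C(C)C1 | intermediate
3 | (±)-7,7-dibromo-1-methoxy-3-methylbicyclo[4.1.0]hept-3-ene (racemic, cis ring fusion) | COC12CC(C)=CCC1C2(Br)Br | intermediate
4 | 2-bromo-6-methylcyclohepta-2,5-dien-1-one | O=C1C(Br)=CCC=C(C)C1 | intermediate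
5 | 3-methyltropone | CC1=CC(=O)C=CC=C1 | intermediate
6 | (1E,3E)-buta-1,3-diene-1,4-diyl diacetate | CC(=O)O/C=C/C=C/OC(C)=O | starting material
7 | (±)-(5R*,6S*,9R*,10S*)-6,9-diacetoxy-4-methylbicyclo[4.4.1]undeca-1,3,7-trien-14-one (racemic; one enantiomer drawn) | O=C1[C@@H]2C(C)=CC=C[C@H]1[C@H](OC(C)=O)C=C[C@@H]2OC(C)=O | intermediate
8 | (5R,6S,9R,10S)-6-acetoxy-9-hydroxy-4-methylbicyclo[4.4.1]undeca-1,3,7-trien-14-one | O=C1[C@@H]2C(C)=CC=C[C@H]1[C@H](O)C=C[C@@H]2OC(C)=O | intermediate
9 | (5R,6S,9R,10S)-6-acetoxy-9-(diethoxyphosphoryloxy)-4-methylbicyclo[4.4.1]undeca-1,3,7-trien-14-one | O=C1[C@@H]2C(C)=CC=C[C@H]1[C@H](OP(=O)(OCC)OCC)C=C[C@@H]2OC(C)=O | intermediate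
10 | ethynyltrimethylsilane | C#C[Si](C)(C)C | starting material
11 | 6-acetoxy-4-methyl-7-[(trimethylsilyl)ethynyl]bicyclo[4.4.1]undeca-1,3,8-trien-14-one (alkynyl trans to O6) | O=C1[C@@H]2C(C)=CC=C[C@H]1C=C[C@@H](C#C[Si](C)(C)C)[C@@H]2OC(C)=O | intermediate
12 | 7-ethynyl-6-hydroxy-4-methylbicyclo[4.4.1]undeca-1,3,8-trien-14-one (ethynyl trans to O6) | O=C1[C@@H]2C(C)=CC=C[C@H]1C=C[C@@H](C#C)[C@@H]2O | intermediate
13 | tert-butyl carbonate of 12 at O6 | O=C1[C@@H]2C(C)=CC=C[C@H]1C=C[C@@H](C#C)[C@@H]2OC(=O)OC(C)(C)C | intermediate
14 | 3,4:8,9-bis-epoxide of 13 (3,4-oxirane syn to C14; 8,9-oxirane cis to O6, trans to ethynyl) | O=C1[C@@H]2[C@]3(C)O[C@@H]3C=C[C@H]1[C@@H]4O[C@@H]4[C@@H](C#C)[C@@H]2OC(=O)OC(C)(C)C | intermediate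
15 | cyclic carbonate between O6 and O4 (C4–O anti to C14), 3-hydroxy (syn to C14), 8,9-epoxide | O=C1[C@@H]2[C@]3(C)[C@H](O)C=C[C@H]1[C@@H]4O[C@@H]4[C@@H](C#C)[C@@H]2OC(=O)O3 | intermediate
16 | cyclic 4,6-carbonate, 3-hydroxy, 9-hydroxy, 8-(4-methoxybenzyloxy) (O8 cis to ethynyl, trans to O9) | O=C1[C@@H]2[C@]3(C)[C@H](O)C=C[C@H]1[C@H](O)[C@@H](OCc4ccc(OC)cc4)[C@@H](C#C)[C@@H]2OC(=O)O3 | intermediate
17 | 1,2-epoxide of 16 (oxirane cis to the C3 hydroxyl) | O=C1[C@@H]2[C@]3(C)[C@H](O)[C@@H]5O[C@@H]5[C@H]1[C@H](O)[C@@H](OCc4ccc(OC)cc4)[C@@H](C#C)[C@@H]2OC(=O)O3 | intermediate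
18 | methyl (4Z)-1,2-epoxy-7-ethynyl-3,6,9-trihydroxy-8-(4-methoxybenzyloxy)-4-methylcyclodec-4-ene-10-carboxylate | COC(=O)[C@H]1[C@H]2O[C@H]2[C@@H](O)/C(C)=C\[C@@H](O)[C@H](C#C)[C@H](OCc3ccc(OC)cc3)[C@H]1O | intermediate
19 | methyl (1(10)E,4Z)-7-ethynyl-2,3,6,9-tetrahydroxy-8-(4-methoxybenzyloxy)-4-methylcyclodeca-1(10),4-diene-10-carboxylate (O2 and O3 cis; C6–C9 as in 32) | COC(=O)/C1=C/[C@@H](O)[C@@H](O)/C(C)=C\[C@@H](O)[C@H](C#C)[C@H](OCc2ccc(OC)cc2)[C@H]1O | intermediate
20 | 2,3-O-(1-methoxyethylidene) orthoester of 19 (orthoester carbon unassigned) | COC(=O)/C1=C/[C@H]3OC(C)(OC)O[C@H]3/C(C)=C\[C@@H](O)[C@H](C#C)[C@H](OCc2ccc(OC)cc2)[C@H]1O | intermediate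
21 | 2-O-acetyl-3-chloro-3-deoxy derivative of 19 (chloride trans to O2) | COC(=O)/C1=C/[C@@H](OC(C)=O)[C@H](Cl)/C(C)=C\[C@@H](O)[C@H](C#C)[C@H](OCc2ccc(OC)cc2)[C@H]1O | intermediate
22 | methyl (1(10)E,4Z)-2,3-epoxy-7-ethynyl-6,9-dihydroxy-8-(4-methoxybenzyloxy)-4-methylcyclodeca-1(10),4-diene-10-carboxylate (C2, C3, C6–C9 as in 32) | COC(=O)/C1=C/[C@H]3O[C@H]3/C(C)=C\[C@@H](O)[C@H](C#C)[C@H](OCc2ccc(OC)cc2)[C@H]1O | intermediate
23 | 2,3-epoxy-9-hydroxy-8-(4-methoxybenzyloxy) germacra-1(10),4,11(13)-trien-12,6-olide 14-methyl ester (trans lactone) | COC(=O)/C1=C/[C@H]3O[C@H]3/C(C)=C\[C@H]4OC(=O)C(=C)[C@@H]4[C@H](OCc2ccc(OC)cc2)[C@H]1O | intermediate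
24 | (R)-2-methylbutanoic acid | CC[C@@H](C)C(=O)O | starting material
25 | 9-O-[(R)-2-methylbutanoyl] derivative of 23 | COC(=O)/C1=C/[C@H]3O[C@H]3/C(C)=C\[C@H]4OC(=O)C(=C)[C@@H]4[C@H](OCc2ccc(OC)cc2)[C@H]1OC(=O)[C@H](C)CC | intermediate
26 | 8-hydroxy-9-[(R)-2-methylbutanoyloxy] epoxy germacranolide methyl ester | COC(=O)/C1=C/[C@H]3O[C@H]3/C(C)=C\[C@H]4OC(=O)C(=C)[C@@H]4[C@H](O)[C@H]1OC(=O)[C@H](C)CC | intermediate
27 | angelic acid | C/C=C(/C)C(=O)O | starting material
28 | (Z)-2-methylbut-2-en-1-ol | C/C=C(/C)CO | intermediate
29 | ((2R,3S)-2,3-dimethyloxiran-2-yl)methanol | OC[C@@]1(C)O[C@H]1C | intermediate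
30 | (2S,3S)-2,3-dimethyloxirane-2-carboxylic acid | OC(=O)[C@@]1(C)O[C@H]1C | intermediate
31 | (2S,3S)-2,3-dimethyloxirane-2-carboxylic 2,4,6-trichlorobenzoic anhydride | O=C(OC(=O)[C@@]1(C)O[C@H]1C)c1c(Cl)cc(Cl)cc1Cl | intermediate
32 | CNP0485260.1: methyl (1(10)E,2R,3S,4Z,6R,7S,8S,9S)-2,3-epoxy-8-[(2S,3S)-2,3-dimethyloxirane-2-carbonyloxy]-9-[(R)-2-methylbutanoyloxy]germacra-1(10),4,11(13)-trien-12,6-olid-14-oate | C=C1C(=O)O[C@@H]2/C=C(/C)[C@@H]3O[C@@H]3/C=C(/C(=O)OC)[C@H](OC(=O)[C@H](C)CC)[C@@H](OC(=O)[C@@]3(C)O[C@H]3C)[C@@H]12 | target

## Step count and least certain steps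

Total step count: 21. Longest linear sequence: 18 steps (steps 1–17 and 21, from 1); steps 18–20 make the side-chain acid.

Step 4 (key step). Competing [4+2] modes of the tropone, slow bond formation at the methyl-flanked terminus and thermal loss of the diene may lower the conversion. Fallback, from 6 back to 7: the acetates of 6 are cleaved with MeLi and the dienediolate is silylated with t-BuMe2SiCl to the more electron-rich (1E,3E)-1,4-bis(tert-butyldimethylsilyloxy)buta-1,3-diene F1. Cycloaddition of F1 with 5 at lower temperature gives the bis-silyl ether adduct F2. HF·pyridine gives the racemic diol F3, and Ac2O/pyridine returns to 7.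

Step 5. The enzyme may discriminate poorly between the two acetates of each enantiomer, or hydrolysis may run on to the diol. Fallback, from 7 back to 8: limited methanolysis (K2CO3, MeOH, −20 °C) and chromatography give the racemic 9-hydroxy-6-acetate F4. (R)-1-Phenylethyl isocyanate converts it into the diastereomeric carbamates F5 and F6, which are separated. HSiCl3/Et3N cleaves the carbamate of F5 and returns 8.

Step 7. Substitution may occur at C9 (direct SN2) instead of C7, the neighbouring acetate may undergo β-elimination from the allyl-copper intermediate, or the alkoxide base may remove the silyl group early. Fallback, from 9 and 10 back to 11: 10 is converted with i-Bu2AlH and catalytic Et3N into the preformed diisobutyl[(trimethylsilyl)ethynyl]alumane F7. F7 substitutes the phosphate in the same anti-SN2' sense under catalysis by an N-heterocyclic-carbene complex of CuCl, without alkoxide base, and gives 11.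

Step 10. Over-oxidation of C1=C2, incomplete reaction at C8=C9 or poor facial selectivity may erode the material. Fallback, from 13 back to 17, one olefin at a time: one equivalent of dimethyldioxirane gives the 3,4-monoepoxide F8. BF3·OEt2 gives the cyclic carbonate allylic alcohol F9. VO(acac)2/t-BuOOH gives the 1,2-epoxide F10, in which C8=C9 is the only electron-rich olefin left. Dimethyldioxirane gives the 8,9-epoxide F11, and acid-catalysed opening with 4-methoxybenzyl alcohol at C8 returns to 17.

Step 13. Several processes may compete with the fragmentation: methanolysis of the cyclic carbonate, re-closure of the 3,4-epoxide by the C3 alkoxide, reversible retro-aldol opening at C9–C10 by the β-alkoxide, or formation of the enoate with the wrong geometry. Fallback, from 17 back to 19: NaBH4 reduces the ketone to the C14 carbinol F12. KN(SiMe3)2 in THF then triggers a Wharton fragmentation from the discrete potassium alkoxide, a stronger donor in an aprotic medium, followed by the same epoxide opening, to give the enal F13. Pinnick oxidation (NaClO2, NaH2PO4, 2-methylbut-2-ene) gives the acid F14, and Me3SiCHN2 in MeOH returns 19.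

Step 15. The Lewis-acidic palladium chloride, or adventitious zerovalent palladium, may open the vinyl epoxide during carbonylation. Fallback, from 19 back to 23, with lactone before epoxide: cyclocarbonylation of 19 under the same conditions gives the lactone triol F15. HC(OMe)3/PPTS and then Me3SiCl give the chloro formate F16, whose formate is cleaved and ring-closed with KHCO3 in MeOH at 0 °C to 23.

## Further compounds

F1 | step 4 | (1E,3E)-1,4-bis(tert-butyldimethylsilyloxy)buta-1,3-diene | CC(C)(C)[Si](C)(C)O/C=C/C=C/O[Si](C)(C)C(C)(C)C
F2 | step 4 | (±)-6,9-bis(tert-butyldimethylsilyloxy)-4-methylbicyclo[4.4.1]undeca-1,3,7-trien-14-one | O=C1[C@@H]2C(C)=CC=C[C@H]1[C@H](O[Si](C)(C)C(C)(C)C)C=C[C@@H]2O[Si](C)(C)C(C)(C)C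
F3 | step 4 | (±)-6,9-dihydroxy-4-methylbicyclo[4.4.1]undeca-1,3,7-trien-14-one | O=C1[C@@H]2C(C)=CC=C[C@H]1[C@H](O)C=C[C@@H]2O
F4 | step 5 | (±)-6-acetoxy-9-hydroxy-4-methylbicyclo[4.4.1]undeca-1,3,7-trien-14-one (racemate of 8) | O=C1[C@@H]2C(C)=CC=C[C@H]1[C@H](O)C=C[C@@H]2OC(C)=O
F5 | step 5 | (R)-1-phenylethyl carbamate of 8 at O9 | O=C1[C@@H]2C(C)=CC=C[C@H]1[C@H](OC(=O)N[C@H](C)c3ccccc3)C=C[C@@H]2OC(C)=O
F6 | step 5 | (R)-1-phenylethyl carbamate of the enantiomer of 8 at O9 | O=C1[C@H]2C(C)=CC=C[C@@H]1[C@@H](OC(=O)N[C@H](C)c3ccccc3)C=C[C@H]2OC(C)=O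
F7 | step 7 | diisobutyl[(trimethylsilyl)ethynyl]alumane | CC(C)C[Al](CC(C)C)C#C[Si](C)(C)C
F8 | step 10 | 3,4-monoepoxide of 13 (oxirane syn to C14) | O=C1[C@@H]2[C@]3(C)O[C@@H]3C=C[C@H]1C=C[C@@H](C#C)[C@@H]2OC(=O)OC(C)(C)C
F9 | step 10 | cyclic 4,6-carbonate, 3-hydroxy, C1=C2 and C8=C9 intact | O=C1[C@@H]2[C@]3(C)[C@H](O)C=C[C@H]1C=C[C@@H](C#C)[C@@H]2OC(=O)O3
F10 | step 10 | 1,2-epoxide of F9 (oxirane cis to the C3 hydroxyl) | O=C1[C@@H]2[C@]3(C)[C@H](O)[C@@H]5O[C@@H]5[C@H]1C=C[C@@H](C#C)[C@@H]2OC(=O)O3
F11 | step 10 | 1,2:8,9-bis-epoxide (8,9-oxirane cis to O6) | O=C1[C@@H]2[C@]3(C)[C@H](O)[C@@H]5O[C@@H]5[C@H]1[C@@H]4O[C@@H]4[C@@H](C#C)[C@@H]2OC(=O)O3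
F12 | step 13 | C14 carbinol of 17 (C14 configuration unassigned) | OC1[C@@H]2[C@]3(C)[C@H](O)[C@@H]5O[C@@H]5[C@H]1[C@H](O)[C@@H](OCc4ccc(OC)cc4)[C@@H](C#C)[C@@H]2OC(=O)O3
F13 | step 13 | (1(10)E,4Z)-7-ethynyl-2,3,6,9-tetrahydroxy-8-(4-methoxybenzyloxy)-4-methylcyclodeca-1(10),4-diene-10-carbaldehyde | O=C/C1=C/[C@@H](O)[C@@H](O)/C(C)=C\[C@@H](O)[C@H](C#C)[C@H](OCc2ccc(OC)cc2)[C@H]1O
F14 | step 13 | the corresponding cyclodecadiene-10-carboxylic acid | OC(=O)/C1=C/[C@@H](O)[C@@H](O)/C(C)=C\[C@@H](O)[C@H](C#C)[C@H](OCc2ccc(OC)cc2)[C@H]1O
F15 | step 15 | 2,3,9-trihydroxy-8-(4-methoxybenzyloxy) germacra-1(10),4,11(13)-trien-12,6-olide 14-methyl ester | COC(=O)/C1=C/[C@@H](O)[C@@H](O)/C(C)=C\[C@H]4OC(=O)C(=C)[C@@H]4[C@H](OCc2ccc(OC)cc2)[C@H]1O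
F16 | step 15 | 3-chloro-3-deoxy-2-O-formyl derivative of F15 (chloride trans to O2) | COC(=O)/C1=C/[C@@H](OC=O)[C@H](Cl)/C(C)=C\[C@H]4OC(=O)C(=C)[C@@H]4[C@H](OCc2ccc(OC)cc2)[C@H]1O
A1 | alternative 1 | 2-hydroxy-3-(triethylsilyloxy) germacranolide, O8 4-methoxybenzyl, O9 tert-butyldimethylsilyl | C=C1C(=O)O[C@@H]2/C=C(/C)[C@H](O[Si](CC)(CC)CC)[C@H](O)/C=C(/C(=O)OC)[C@H](O[Si](C)(C)C(C)(C)C)[C@@H](OCc3ccc(OC)cc3)[C@@H]12
A2 | alternative 1 | open-chain E β-iodoenoate C2 aldehyde | I/C=C(/C(=O)OC)[C@H](O[Si](C)(C)C(C)(C)C)[C@@H](OCc1ccc(OC)cc1)[C@H]2C(=C)C(=O)O[C@@H]2/C=C(/C)[C@H](O[Si](CC)(CC)CC)C=O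
A3 | alternative 2 | seven-membered diisopropyl dioxasilepine containing Z C4=C5 | CC1=C[C@@H](O[Si](C(C)C)(C(C)C)O[C@@H]1[C@@H](OS(C)(=O)=O)CO[Si](C)(C)C(C)(C)C)[C@H](C(=C)CO[Si](C)(C)C(C)(C)C)[C@H](OCc2ccc(OC)cc2)[C@@H](O[Si](CC)(CC)CC)CC(=O)OC
A4 | alternative 2 | diisopropylsilylene-bridged diene (C4 isopropenyl, C5 vinyl) | C=C[C@@H](O[Si](C(C)C)(C(C)C)O[C@@H](C(C)=C)[C@@H](OS(C)(=O)=O)CO[Si](C)(C)C(C)(C)C)[C@H](C(=C)CO[Si](C)(C)C(C)(C)C)[C@H](OCc1ccc(OC)cc1)[C@@H](O[Si](CC)(CC)CC)CC(=O)OC
A5 | alternative 3 | 11,13-dihydro-13-nor epoxy germacranolide, O8 4-methoxybenzyl, O9 tert-butyldimethylsilyl | C1C(=O)O[C@@H]2/C=C(/C)[C@@H]3O[C@@H]3/C=C(/C(=O)OC)[C@H](O[Si](C)(C)C(C)(C)C)[C@@H](OCc4ccc(OC)cc4)[C@@H]12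
A6 | alternative 3 | allylic diphenylsulfonium triflate bearing the C2 enal | O=C/C=C(/C(=O)OC)[C@H](O[Si](C)(C)C(C)(C)C)[C@@H](OCc1ccc(OC)cc1)[C@H]2CC(=O)O[C@@H]2/C=C(/C)C[S+](c3ccccc3)c4ccccc4.[O-]S(=O)(=O)C(F)(F)F
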